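## Retrosynthetic overview

1. The oxirane is formed last, as in the biosynthesis, by hydroxyl-directed asymmetric epoxidation of the 15-hydroxy-4-ene of a germacra-1(10),4,11(13)-triene triester.
2. The ten-membered ring is closed by a farnesyl-type C6–C7 cyclisation. The C6 allyl cation is unmasked from a 3-alkyl-2,5-dihydrofuran, which releases the free 15-OH and locks the 4,5 geometry. It is trapped by a terminal 2-(acetoxymethyl)allylsilane, and silyl loss gives the 11(13)-methylene.
3. The acyclic precursor comes from cross-metathesis (C7=C11), isobutyrylation and catalytic asymmetric allylboration of an enal (C8–C9 bond, sets C9).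
4. The enal comes from a Morita–Baylis–Hillman reaction with acrolein and an acyloxy transposition with a syn-aldol-derived acid (sets the C1(10) geometry, installs the C14 ester). The aldehyde comes from an allenol cycloisomerisation.
5. Ring order: dihydrofuran (temporary), then the ten-membered carbocycle, then the oxirane.

Assumption: germacrane numbering is used for the macrocycle (ring C1–C10, C11–C13 on C7, C14 on C10, C15 on C4), and the allylboronate, the silylmethyl allyl acetate, the chlorobutynol and the (R)-propionyl oxazolidinone are taken as catalogue chemicals.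

## Route

Step 1
Reactants: 1 (4R)-4-benzyl-3-propanoyl-1,3-oxazolidin-2-one; 2 acetaldehyde
Product: 4 (4R)-4-benzyl-3-[(2R,3S)-3-hydroxy-2-methylbutanoyl]-1,3-oxazolidin-2-one, via chlorotitanium enolate 3 (not isolated)
Conditions: TiCl4 (1.05 equiv), iPr2NEt (1.1 equiv), N-methylpyrrolidinone (1.0 equiv), CH2Cl2, 0 °C; then 2 (3 equiv), −78 to 0 °C; aq NH4Cl
Reagents that add atoms: none
Why: Titanium-mediated Evans syn aldol (soft enolisation); the Z-enolate reacts through a non-chelated Zimmerman–Traxler chair on the face away from the benzyl group, which sets 2R and 3S together.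

Step 2
Reactants: 4 (4R)-4-benzyl-3-[(2R,3S)-3-hydroxy-2-methylbutanoyl]-1,3-oxazolidin-2-one
Product: 5 (4R)-4-benzyl-3-{(2R,3S)-2-methyl-3-[(triethylsilyl)oxy]butanoyl}-1,3-oxazolidin-2-one
Conditions: Et3SiCl, imidazole, DMF, 0 °C to rt
Reagents that add atoms: chlorotriethylsilane, CC[Si](Cl)(CC)CC
Why: Imidazole-promoted silylation masks the β-hydroxyl so that the acid can be used as an acyl donor; no stereocentre is touched.

Step 3
Reactants: 5 (4R)-4-benzyl-3-{(2R,3S)-2-methyl-3-[(triethylsilyl)oxy]butanoyl}-1,3-oxazolidin-2-one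
Product: 7 (2R,3S)-2-methyl-3-[(triethylsilyl)oxy]butanoic acid, via lithium peroxycarboxylate 6 (not isolated)
Conditions: LiOH, H2O2, THF/H2O 3:1, 0 °C; then Na2SO3; then 1 M HCl to pH 4, 0 °C
Reagents that add atoms: hydrogen peroxide, OO
Why: Evans auxiliary cleavage; hydroperoxide attacks only the exocyclic carbonyl and does not epimerise the α-centre.

Step 4
Reactants: 8 4-chlorobut-2-yn-1-ol; 9 2-(2-bromoethyl)-1,3-dioxolane
Product: 11 2-[2-(1,3-dioxolan-2-yl)ethyl]buta-2,3-dien-1-ol, via Grignard reagent 10 (not isolated)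
Conditions: 9, Mg, THF, 25 °C; 8, MeMgCl (1.0 equiv), THF, −40 °C; then 10 (1.3 equiv), CuBr·SMe2 (10 mol%), −40 to 0 °C; aq NH4Cl
Reagents that add atoms: none
Why: Copper-catalysed SN2' substitution of the propargylic chloride by the alkyl Grignard reagent gives the 2-substituted buta-2,3-dien-1-ol; the alkoxide is pre-formed so that no functional Grignard reagent is wasted.

Step 5
Reactants: 11 2-[2-(1,3-dioxolan-2-yl)ethyl]buta-2,3-dien-1-ol
Product: 13 3-(2,5-dihydrofuran-3-yl)propanal, via dihydrofuran acetal 12 (not isolated)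
Conditions: AgNO3 (10 mol%), acetone/H2O 4:1, rt, dark; then 2 M HCl, rt
Reagents that add atoms: water, O
Why: AgNO3-catalysed 5-endo cycloisomerisation of the α-allenol gives the 3-substituted 2,5-dihydrofuran, which already holds C15–O and C6 cis across the future C4=C5 bond; aqueous acid then hydrolyses the dioxolane.

Step 6
Reactants: 13 3-(2,5-dihydrofuran-3-yl)propanal; 14 prop-2-enal (acrolein)
Product: 15 2-[3-(2,5-dihydrofuran-3-yl)-1-hydroxypropyl]prop-2-enal (racemic)
Conditions: 14 (2 equiv, slow addition), DABCO (30 mol%), 1,4-dioxane/H2O 1:1, 0 °C to rt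
Reagents that add atoms: none
Why: Morita–Baylis–Hillman reaction of the DABCO–acrolein zwitterion with the aliphatic aldehyde; the new carbinol centre needs no control because it becomes sp2 in step 7.

Step 7
Reactants: 15 2-[3-(2,5-dihydrofuran-3-yl)-1-hydroxypropyl]prop-2-enal; 7 (2R,3S)-2-methyl-3-[(triethylsilyl)oxy]butanoic acid
Product: 17 (2E)-5-(2,5-dihydrofuran-3-yl)-2-formylpent-2-en-1-yl (2R,3S)-2-methyl-3-[(triethylsilyl)oxy]butanoate, via secondary allylic ester 16 (not isolated)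
Conditions: 7 (1.2 equiv), DCC, DMAP (10 mol%), CH2Cl2, 0 °C; then DABCO (1.0 equiv), rt
Reagents that add atoms: none
Why: Steglich esterification followed by DABCO-mediated SN2'–SN2' transposition of the Baylis–Hillman ester moves the acyloxy group to C14 and gives the conjugated, thermodynamically favoured E-enal (formyl trans to the chain), which is the C1(10) geometry of the target.

Step 8
Reactants: 17 (2E)-5-(2,5-dihydrofuran-3-yl)-2-formylpent-2-en-1-yl (2R,3S)-2-methyl-3-[(triethylsilyl)oxy]butanoate; 18 2-allyl-4,4,5,5-tetramethyl-1,3,2-dioxaborolane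
Product: 20 (2E)-5-(2,5-dihydrofuran-3-yl)-2-[(1S)-1-hydroxybut-3-en-1-yl]pent-2-en-1-yl (2R,3S)-2-methyl-3-[(triethylsilyl)oxy]butanoate, via pinacol borate ester 19 (not isolated)
Conditions: 18 (1.5 equiv), (S)-3,3'-bis(2,4,6-triisopropylphenyl)-1,1'-binaphthyl-2,2'-diyl hydrogen phosphate (5 mol%), 4 Å molecular sieves, toluene, −30 °C; aq NaHCO3
Reagents that add atoms: none
Why: Chiral-phosphoric-acid-catalysed allylboration through a closed six-membered chair transition state; the (S)-catalyst, chosen by analogy with benzaldehyde-type substrates, directs allyl to the Si face and sets C9 as S (to be confirmed by Mosher analysis).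

Step 9
Reactants: 20 (2E)-5-(2,5-dihydrofuran-3-yl)-2-[(1S)-1-hydroxybut-3-en-1-yl]pent-2-en-1-yl (2R,3S)-2-methyl-3-[(triethylsilyl)oxy]butanoate; 21 2-methylpropanoic anhydride
Product: 22 (2E)-5-(2,5-dihydrofuran-3-yl)-2-[(1S)-1-(2-methylpropanoyloxy)but-3-en-1-yl]pent-2-en-1-yl (2R,3S)-2-methyl-3-[(triethylsilyl)oxy]butanoate
Conditions: 21 (1.5 equiv), Et3N, DMAP (10 mol%), CH2Cl2, 0 °C to rt
Reagents that add atoms: none
Why: DMAP-catalysed acylation of the only free hydroxyl; the C9 stereocentre is untouched.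

Step 10
Reactants: 22 (2E)-5-(2,5-dihydrofuran-3-yl)-2-[(1S)-1-(2-methylpropanoyloxy)but-3-en-1-yl]pent-2-en-1-yl (2R,3S)-2-methyl-3-[(triethylsilyl)oxy]butanoate; 23 2-[(trimethylsilyl)methyl]prop-2-en-1-yl acetate
Product: 24 (2E)-2-{(1S)-5-acetoxy-1-(2-methylpropanoyloxy)-4-[(trimethylsilyl)methyl]pent-3-en-1-yl}-5-(2,5-dihydrofuran-3-yl)pent-2-en-1-yl (2R,3S)-2-methyl-3-[(triethylsilyl)oxy]butanoate (E/Z mixture at the new olefin)
Conditions: 23 (8 equiv), second-generation Hoveyda–Grubbs catalyst (H2IMes)Cl2Ru=CH(C6H4-2-OiPr) (10 mol%), CH2Cl2, 40 °C, argon sparge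
Reagents that add atoms: none
Why: Olefin cross-metathesis between the only monosubstituted alkene and a 1,1-disubstituted alkene that cannot homodimerise; the trisubstituted and dihydrofuran olefins are inert, and both olefin isomers converge in step 11.

Step 11
Reactants: 24 (2E)-2-{(1S)-5-acetoxy-1-(2-methylpropanoyloxy)-4-[(trimethylsilyl)methyl]pent-3-en-1-yl}-5-(2,5-dihydrofuran-3-yl)pent-2-en-1-yl (2R,3S)-2-methyl-3-[(triethylsilyl)oxy]butanoate
Product: 26 (1(10)E,4Z,7S,9S)-12-acetoxy-15-hydroxy-9-(2-methylpropanoyloxy)germacra-1(10),4,11(13)-trien-14-yl (2R,3S)-3-hydroxy-2-methylbutanoate, via bis-silyl macrocycle 25 (not isolated)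
Conditions: Me3SiOTf (0.3 equiv), 2,6-di-tert-butyl-4-methylpyridine (0.5 equiv), CH2Cl2, 24 added over 10 h to 0.5 mM, −78 to −40 °C; then pyridine, HF·pyridine, THF, 0 °C
Reagents that add atoms: none
Why: Proposed new method: Me3SiOTf silylates the dihydrofuran oxygen and the O–C6 bond ionises (only this cleavage gives a tertiary-terminated allyl cation, and the ring holds C15 cis to C6, so the cation has the farnesyl-type geometry and C15 leaves as its silyl ether); the allylsilane γ-carbon C7 attacks the primary terminus C6 (closure of a six-membered ring onto the ester-deactivated C1(10) olefin is geometrically impossible from this geometry), and loss of Me3Si+ from the β-silyl cation gives the C11(13) methylene and regenerates Me3SiOTf, a net silyl shift from C13 to O15; C7 is set by 1,3-induction from C9 in a crown-like chair transition state that keeps the C9 ester and the C11 unit pseudo-equatorial (7,9-cis, estimated about 4:1, minor isomer removed after desilylation); closest known chemistry is the Hosomi–Sakurai allylation of ionisable allylic ethers and acetals, including Lewis-acid additions of 2-(acetoxymethyl)allylsilanes, the Lewis-acid cleavage of 2,5-dihydrofurans to (Z)-4-substituted but-2-enyl derivatives, and allyl- or epoxide-initiated cation–olefin cyclisations.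

Step 12
Reactants: 26 (1(10)E,4Z,7S,9S)-12-acetoxy-15-hydroxy-9-(2-methylpropanoyloxy)germacra-1(10),4,11(13)-trien-14-yl (2R,3S)-3-hydroxy-2-methylbutanoate
Product: 27 (1(10)E,4S,5R,7R,9S)-12-acetoxy-4,5-epoxy-15-hydroxy-9-(2-methylpropanoyloxy)germacra-1(10),11(13)-dien-14-yl (2R,3S)-3-hydroxy-2-methylbutanoate (CNP0256542.1)
Conditions: Ti(OiPr)4 (1.0 equiv), L-(+)-diethyl tartrate (1.2 equiv), t-BuOOH (2 equiv, decane), 4 Å molecular sieves, CH2Cl2, −20 °C; aq tartaric acid work-up
Reagents that add atoms: tert-butyl hydroperoxide, CC(C)(C)OO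
Why: Sharpless asymmetric epoxidation: the titanium tartrate binds the C15 allylic alcohol and delivers oxygen only to C4=C5, L-(+)-tartrate giving 4S,5R, which is also the outer face of the preferred crown conformer (matched case), while the ester-deactivated C1(10) and C11(13) olefins do not react.

In 25 and 26 both ring olefins are ring-trans (C2/C9 and C3/C6 on opposite sides). The descriptors 4Z and 7S differ from those of the target only because the CIP priorities change; the spatial arrangement is the same.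

## Compound list

1 | (4R)-4-benzyl-3-propanoyl-1,3-oxazolidin-2-one | CCC(=O)N1[C@H](Cc2ccccc2)COC1=O | starting material
2 | acetaldehyde | CC=O | starting material
3 | trichlorotitanium (Z)-enolate of 1 (methyl cis to O–Ti) | C/C=C(\O[Ti](Cl)(Cl)Cl)N1[C@H](Cc2ccccc2)COC1=O | intermediate
4 | (4R)-4-benzyl-3-[(2R,3S)-3-hydroxy-2-methylbutanoyl]-1,3-oxazolidin-2-one | O=C([C@H](C)[C@H](C)O)N1[C@H](Cc2ccccc2)COC1=O | intermediate
5 | (4R)-4-benzyl-3-{(2R,3S)-2-methyl-3-[(triethylsilyl)oxy]butanoyl}-1,3-oxazolidin-2-one | O=C([C@H](C)[C@H](C)O[Si](CC)(CC)CC)N1[C@H](Cc2ccccc2)COC1=O | intermediate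
6 | lithium (2R,3S)-2-methyl-3-[(triethylsilyl)oxy]butaneperoxoate | [Li+].[O-]OC(=O)[C@H](C)[C@H](C)O[Si](CC)(CC)CC | intermediate
7 | (2R,3S)-2-methyl-3-[(triethylsilyl)oxy]butanoic acid | OC(=O)[C@H](C)[C@H](C)O[Si](CC)(CC)CC | intermediate
8 | 4-chlorobut-2-yn-1-ol | OCC#CCCl | starting material
9 | 2-(2-bromoethyl)-1,3-dioxolane | BrCCC1OCCO1 | starting material
10 | [2-(1,3-dioxolan-2-yl)ethyl]magnesium bromide | Br[Mg]CCC1OCCO1 | intermediate
11 | 2-[2-(1,3-dioxolan-2-yl)ethyl]buta-2,3-dien-1-ol | OCC(CCC1OCCO1)=C=C | intermediate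
12 | 2-[2-(2,5-dihydrofuran-3-yl)ethyl]-1,3-dioxolane | C1(CCC2OCCO2)=CCOC1 | intermediate
13 | 3-(2,5-dihydrofuran-3-yl)propanal | O=CCCC1=CCOC1 | intermediate
14 | prop-2-enal (acrolein) | C=CC=O | starting material
15 | 2-[3-(2,5-dihydrofuran-3-yl)-1-hydroxypropyl]prop-2-enal (racemic) | C=C(C=O)C(O)CCC1=CCOC1 | intermediate
16 | 1-(2,5-dihydrofuran-3-yl)-4-formylpent-4-en-3-yl (2R,3S)-2-methyl-3-[(triethylsilyl)oxy]butanoate (both epimers at the carbinol carbon) | C=C(C=O)C(CCC1=CCOC1)OC(=O)[C@H](C)[C@H](C)O[Si](CC)(CC)CC | intermediate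
17 | (2E)-5-(2,5-dihydrofuran-3-yl)-2-formylpent-2-en-1-yl (2R,3S)-2-methyl-3-[(triethylsilyl)oxy]butanoate | O=C/C(COC(=O)[C@H](C)[C@H](C)O[Si](CC)(CC)CC)=C/CCC1=CCOC1 | intermediate
18 | 2-allyl-4,4,5,5-tetramethyl-1,3,2-dioxaborolane | C=CCB1OC(C)(C)C(C)(C)O1 | starting material
19 | pinacol borate ester of 20 (O–B(pin) on the S carbinol) | C=CC[C@H](OB1OC(C)(C)C(C)(C)O1)/C(COC(=O)[C@H](C)[C@H](C)O[Si](CC)(CC)CC)=C/CCC2=CCOC2 | intermediate
20 | (2E)-5-(2,5-dihydrofuran-3-yl)-2-[(1S)-1-hydroxybut-3-en-1-yl]pent-2-en-1-yl (2R,3S)-2-methyl-3-[(triethylsilyl)oxy]butanoate | C=CC[C@H](O)/C(COC(=O)[C@H](C)[C@H](C)O[Si](CC)(CC)CC)=C/CCC1=CCOC1 | intermediate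
21 | 2-methylpropanoic anhydride | CC(C)C(=O)OC(=O)C(C)C | starting material
22 | (2E)-5-(2,5-dihydrofuran-3-yl)-2-[(1S)-1-(2-methylpropanoyloxy)but-3-en-1-yl]pent-2-en-1-yl (2R,3S)-2-methyl-3-[(triethylsilyl)oxy]butanoate | C=CC[C@H](OC(=O)C(C)C)/C(COC(=O)[C@H](C)[C@H](C)O[Si](CC)(CC)CC)=C/CCC1=CCOC1 | intermediate
23 | 2-[(trimethylsilyl)methyl]prop-2-en-1-yl acetate | CC(=O)OCC(=C)C[Si](C)(C)C | starting material
24 | (2E)-2-{(1S)-5-acetoxy-1-(2-methylpropanoyloxy)-4-[(trimethylsilyl)methyl]pent-3-en-1-yl}-5-(2,5-dihydrofuran-3-yl)pent-2-en-1-yl (2R,3S)-2-methyl-3-[(triethylsilyl)oxy]butanoate (E/Z mixture at C7=C11) | CC(=O)OCC(C[Si](C)(C)C)=CC[C@H](OC(=O)C(C)C)/C(COC(=O)[C@H](C)[C@H](C)O[Si](CC)(CC)CC)=C/CCC1=CCOC1 | intermediate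
25 | (1(10)E,4Z,7S,9S)-12-acetoxy-9-(2-methylpropanoyloxy)-15-[(trimethylsilyl)oxy]germacra-1(10),4,11(13)-trien-14-yl (2R,3S)-2-methyl-3-[(triethylsilyl)oxy]butanoate | C=C(COC(C)=O)[C@@H]1C[C@H](OC(=O)C(C)C)/C(COC(=O)[C@H](C)[C@H](C)O[Si](CC)(CC)CC)=C/CC/C(CO[Si](C)(C)C)=C/C1 | intermediate
26 | (1(10)E,4Z,7S,9S)-12-acetoxy-15-hydroxy-9-(2-methylpropanoyloxy)germacra-1(10),4,11(13)-trien-14-yl (2R,3S)-3-hydroxy-2-methylbutanoate | C=C(COC(C)=O)[C@@H]1C[C@H](OC(=O)C(C)C)/C(COC(=O)[C@H](C)[C@H](C)O)=C/CC/C(CO)=C/C1 | intermediate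
27 | (1(10)E,4S,5R,7R,9S)-12-acetoxy-4,5-epoxy-15-hydroxy-9-(2-methylpropanoyloxy)germacra-1(10),11(13)-dien-14-yl (2R,3S)-3-hydroxy-2-methylbutanoate | C=C(COC(C)=O)[C@@H]1C[C@H](OC(=O)C(C)C)/C(COC(=O)[C@H](C)[C@H](C)O)=C/CC[C@@]2(CO)O[C@@H]2C1 | target

## Step count and risks

Total step count: 12. Longest linear sequence: 9 (steps 4 to 12; the acid branch, steps 1 to 3, joins at step 7 and is equally long).

**Step 11 (macrocyclisation).** The dihydrofuran may not ionise selectively beside three allylic esters, the ten-membered closure competes with oligomerisation and elimination, and the 7,9-cis selectivity is only an estimate. The fallback sets out from 24 and comes back at 25. Compound 24 is opened with Me3SiBr (1.1 equiv, 2,6-di-tert-butyl-4-methylpyridine, CH2Cl2, −78 °C), which cleaves the less hindered allylic O–C6 bond and gives the (Z)-allylic bromide 15-O-trimethylsilyl ether F1. F1 is then added slowly to AgOTf (1.2 equiv) in CH2Cl2 at −78 °C (0.5 mM). Irreversible bromide abstraction, instead of reversible ether ionisation, generates the allyl cation from a discrete, characterisable farnesyl-bromide-type electrophile. Cyclisation gives 25, and the HF·pyridine stage of step 11 follows.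

**Step 10 (cross-metathesis).** A 1,1-disubstituted olefin carrying two branched allylic groups may be too hindered to give a trisubstituted olefin in useful yield. The fallback sets out from 22 and comes back at 24. Cross-metathesis of 22 with the more reactive acrolein-type partner 2-[(trimethylsilyl)methyl]prop-2-enal (3 equiv, second-generation Grubbs catalyst (H2IMes)(PCy3)Cl2Ru=CHPh, CH2Cl2, 40 °C) gives the α-(silylmethyl) enal F2. Reduction with NaBH4/CeCl3·7H2O (MeOH, −40 °C) gives the allylic alcohol F3, and Ac2O/pyridine/DMAP gives 24 as a single olefin isomer.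

**Step 6 (Baylis–Hillman reaction with acrolein).** Acrolein oligomerises under amine catalysis and the adduct is labile. The fallback sets out from 13 and comes back at 17, replacing steps 6 and 7. Methyl acrylate/DABCO (neat, rt) gives the Baylis–Hillman ester methyl 2-[3-(2,5-dihydrofuran-3-yl)-1-hydroxypropyl]prop-2-enoate F4. NBS/Me2S (CH2Cl2, 0 °C) gives the rearranged methyl (2Z)-2-(bromomethyl)-5-(2,5-dihydrofuran-3-yl)pent-2-enoate F5. Reduction with iBu2AlH (CH2Cl2, −78 °C) gives (2Z)-2-(bromomethyl)-5-(2,5-dihydrofuran-3-yl)pent-2-en-1-ol F6. Displacement of bromide with the caesium salt of 7 (Cs2CO3, DMF, 0 °C) gives the mono-ester (2Z)-5-(2,5-dihydrofuran-3-yl)-2-(hydroxymethyl)pent-2-en-1-yl (2R,3S)-2-methyl-3-[(triethylsilyl)oxy]butanoate F7. MnO2 (CH2Cl2, rt) oxidises the remaining allylic alcohol to 17.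

## Further compounds

F1 | step 11 | (Z)-allylic bromide from ring opening of 24 (C6–Br, C15–OSiMe3, C15 cis to C6) | BrC/C=C(\CO[Si](C)(C)C)CC/C=C(COC(=O)[C@H](C)[C@H](C)O[Si](CC)(CC)CC)/[C@@H](OC(=O)C(C)C)CC=C(COC(C)=O)C[Si](C)(C)C
F2 | step 10 | cross-metathesis enal from 22 (C12 formyl trans to the chain, C13 CH2SiMe3) | O=C/C(C[Si](C)(C)C)=C/C[C@H](OC(=O)C(C)C)/C(COC(=O)[C@H](C)[C@H](C)O[Si](CC)(CC)CC)=C/CCC1=CCOC1
F3 | step 10 | allylic alcohol from reduction of F2 (C12 CH2OH) | OC/C(C[Si](C)(C)C)=C/C[C@H](OC(=O)C(C)C)/C(COC(=O)[C@H](C)[C@H](C)O[Si](CC)(CC)CC)=C/CCC1=CCOC1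
F4 | step 6 | methyl 2-[3-(2,5-dihydrofuran-3-yl)-1-hydroxypropyl]prop-2-enoate (racemic) | C=C(C(=O)OC)C(O)CCC1=CCOC1
F5 | step 6 | methyl (2Z)-2-(bromomethyl)-5-(2,5-dihydrofuran-3-yl)pent-2-enoate | COC(=O)/C(CBr)=C/CCC1=CCOC1
F6 | step 6 | (2Z)-2-(bromomethyl)-5-(2,5-dihydrofuran-3-yl)pent-2-en-1-ol | OC/C(CBr)=C/CCC1=CCOC1
F7 | step 6 | (2Z)-5-(2,5-dihydrofuran-3-yl)-2-(hydroxymethyl)pent-2-en-1-yl (2R,3S)-2-methyl-3-[(triethylsilyl)oxy]butanoate | OC/C(COC(=O)[C@H](C)[C@H](C)O[Si](CC)(CC)CC)=C/CCC1=CCOC1
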